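Ring C of the flavanone half is opened at its two bonds to ring A, O1–C8a and C4–C4a. These adjacent ring-A carbons are the two termini of an aryne, and the C5 oxygen next to C4a fixes the polarity of addition. In the key step an anti aldol adduct, an N-acyl oxazolidinone that already carries C2, C3 and the complete protected flavone half, is annulated with 3,5-bis(benzyloxy)benzyne: the carbinol oxygen arylates at C8a and the resulting aryl anion closes ring C on the imide carbonyl, expelling the auxiliary. The flavone half comes from luteolin by C8 iodination and enolate arylation; sulfation of the lone free 7''-hydroxyl and hydrogenolysis finish the route.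

Key step: step 10

Assumption: the target is drawn as the free hydrogen sulfate, so it is purified as its sodium salt and protonated with one equivalent of acid in the last operation.

Numbering: the flavanone half is unprimed (C2, C3, C4, ring A, 4' on ring B), the flavone half is double-primed (5'', 7'', 8''), and its catechol ring is triple-primed; before the coupling, luteolin numbering (5, 7, 8, 3', 4') is used. The target is the (2R,3S) 2,3-trans flavanone.

Step 1
Reactants: 1 luteolin; 2 dichlorodiphenylmethane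
Product: 3 3',4'-O-(diphenylmethylene)luteolin
Conditions: Ph2CCl2, Ph2O, 175 °C
Reagents that add atoms: dichlorodiphenylmethane ClC(Cl)(c1ccccc1)c1ccccc1
Why: Ketalisation with a gem-dichloride, in which only the 3',4'-catechol can close the five-membered 1,3-benzodioxole, so the 5- and 7-hydroxyls stay free.

Step 2
Reactants: 3 3',4'-O-(diphenylmethylene)luteolin; 4 4-methoxybenzyl chloride; 5 benzyl bromide
Product: 7 5-O-benzyl-7-O-(4-methoxybenzyl)-3',4'-O-(diphenylmethylene)luteolin, via 7-O-(4-methoxybenzyl) ether 6 (not isolated)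
Conditions: 4 (1.05 equiv), K2CO3, DMF, 25 °C; then 5 (2 equiv), K2CO3, 70 °C
Reagents that add atoms: 4-methoxybenzyl chloride COc1ccc(CCl)cc1; benzyl bromide BrCc1ccccc1
Why: Two Williamson etherifications in sequence, in which the acidic and unhindered 7-OH alkylates at room temperature whereas the 5-OH, hydrogen-bonded to the C4 carbonyl, reacts only with the second halide on heating, so the 7-oxygen alone carries the acid-labile group.

Step 3
Reactants: 7 5-O-benzyl-7-O-(4-methoxybenzyl)-3',4'-O-(diphenylmethylene)luteolin; 8 N-iodosuccinimide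
Product: 9 8-iodo-5-O-benzyl-7-O-(4-methoxybenzyl)-3',4'-O-(diphenylmethylene)luteolin
Conditions: NIS (1.05 equiv), CF3CO2H (5 mol%), MeCN, 0 °C to 25 °C
Reagents that add atoms: N-iodosuccinimide O=C1CCC(=O)N1I
Why: Electrophilic aromatic iodination, which in 5,7-dialkoxyflavones should favour C8 (flanked by the ring oxygen and one ether) over C6 (between two bulky benzylic ethers), while the catechol ring is deactivated by the pyranone.

Step 4
Reactants: 10 (R)-3-acetyl-4-benzyloxazolidin-2-one; 11 chlorotrimethylsilane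
Product: 13 (R)-4-benzyl-3-[1-(trimethylsilyloxy)ethenyl]oxazolidin-2-one, via lithium enolate 12 (not isolated)
Conditions: LiN(SiMe3)2, Me3SiCl, THF, −78 °C
Reagents that add atoms: chlorotrimethylsilane C[Si](C)(C)Cl
Why: Kinetic enolisation of the acetyl imide with O-silylation under in situ quench should give the silyl ketene N,O-acetal before the enolate can self-condense.

Step 5
Reactants: 9 8-iodo-5-O-benzyl-7-O-(4-methoxybenzyl)-3',4'-O-(diphenylmethylene)luteolin; 13 (R)-4-benzyl-3-[1-(trimethylsilyloxy)ethenyl]oxazolidin-2-one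
Product: 14 (R)-4-benzyl-3-{2-[5-O-benzyl-7-O-(4-methoxybenzyl)-3',4'-O-(diphenylmethylene)luteolin-8-yl]acetyl}oxazolidin-2-one
Conditions: Pd(dba)2 (5 mol%), P(t-Bu)3 (10 mol%), ZnF2 (0.6 equiv), DMF, 80 °C
Reagents that add atoms: (R)-4-benzyl-3-[1-(trimethylsilyloxy)ethenyl]oxazolidin-2-one C=C(O[Si](C)(C)C)N1[C@H](Cc2ccccc2)COC1=O
Why: Palladium-catalysed alpha-arylation of a silyl enolate (oxidative addition of zerovalent palladium into the C8–I bond, zinc fluoride-promoted transmetalation, reductive elimination), whose near-neutral conditions spare the flavone and the imide and in which the di-ortho-substituted aryl group should disfavour a second arylation.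

Step 6
Reactants: 14 (R)-4-benzyl-3-{2-[5-O-benzyl-7-O-(4-methoxybenzyl)-3',4'-O-(diphenylmethylene)luteolin-8-yl]acetyl}oxazolidin-2-one; 15 4-(benzyloxy)benzaldehyde
Product: 17 (R)-4-benzyl-3-{(2S,3R)-3-[4-(benzyloxy)phenyl]-3-hydroxy-2-[5-O-benzyl-7-O-(4-methoxybenzyl)-3',4'-O-(diphenylmethylene)luteolin-8-yl]propanoyl}oxazolidin-2-one (anti aldol adduct), via O-trimethylsilyl ether 16 (not isolated)
Conditions: MgCl2 (0.5 equiv), Et3N, Me3SiCl, EtOAc, 25 °C; then 1 M HCl, THF, 0 °C
Reagents that add atoms: 4-(benzyloxy)benzaldehyde O=Cc1ccc(OCc2ccccc2)cc1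
Why: Magnesium chloride-catalysed direct anti-aldol of an N-acyl oxazolidinone, in which the chelated Z-enolate should be attacked on the face opposite the auxiliary benzyl group (setting the alpha carbon as S, hence the R auxiliary), the boat-type transition state gives the anti relationship (carbinol carbon R), and silylation of the aldolate makes the addition irreversible.

Step 7
Reactants: 18 3,5-bis(benzyloxy)phenol; 19 isopropyl isocyanate
Product: 20 3,5-bis(benzyloxy)phenyl N-isopropylcarbamate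
Conditions: i-PrNCO, Et3N (10 mol%), CH2Cl2, 25 °C
Reagents that add atoms: isopropyl isocyanate CC(C)N=C=O
Why: Addition of the phenol to the isocyanate gives a carbamate that is a strong ortho-directing group and can later be removed under mild base.

Step 8
Reactants: 20 3,5-bis(benzyloxy)phenyl N-isopropylcarbamate; 11 chlorotrimethylsilane
Product: 24 3,5-bis(benzyloxy)-2-(trimethylsilyl)phenyl N-isopropylcarbamate, via N-silyl carbamate 21 (not isolated), via aryllithium 22 (not isolated), via N-silyl C-silyl carbamate 23 (not isolated)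
Conditions: t-BuMe2SiOTf, TMEDA, Et2O, 0 °C; n-BuLi, TMEDA, −78 °C; Me3SiCl, −78 °C to 25 °C; aq. NaHSO4
Reagents that add atoms: chlorotrimethylsilane C[Si](C)(C)Cl
Why: Directed ortho-metalation, in which after N-silylation the carbamate and the neighbouring benzyloxy group jointly direct lithiation to C2 (the two ortho positions are equivalent by symmetry) and the aryllithium is silylated, the fast lithiation at −78 °C preceding any attack on the benzylic ether positions.

Step 9
Reactants: 24 3,5-bis(benzyloxy)-2-(trimethylsilyl)phenyl N-isopropylcarbamate; 25 N-phenylbis(trifluoromethanesulfonimide)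
Product: 27 3,5-bis(benzyloxy)-2-(trimethylsilyl)phenyl trifluoromethanesulfonate, via 3,5-bis(benzyloxy)-2-(trimethylsilyl)phenol 26 (not isolated)
Conditions: DBU, Et2NH, MeCN, 40 °C; then PhNTf2, 25 °C
Reagents that add atoms: N-phenylbis(trifluoromethanesulfonimide) O=S(=O)(N(c1ccccc1)S(=O)(=O)C(F)(F)F)C(F)(F)F
Why: Base-induced fragmentation of the carbamate to phenoxide and isopropyl isocyanate (trapped by diethylamine), followed by triflation of the phenoxide in the same flask, should deliver the o-silylaryl triflate without protodesilylation.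

Step 10
Reactants: 17 anti aldol adduct; 27 3,5-bis(benzyloxy)-2-(trimethylsilyl)phenyl trifluoromethanesulfonate
Product: 30 (2R,3S)-5,7-bis(benzyloxy)-2-[4-(benzyloxy)phenyl]-3-[5-O-benzyl-7-O-(4-methoxybenzyl)-3',4'-O-(diphenylmethylene)luteolin-8-yl]chroman-4-one, via 3,5-bis(benzyloxy)benzyne 28 (not isolated), via aryl anion adduct 29 (not isolated)
Conditions: CsF (4 equiv), 27 (1.5 equiv), THF, 50 °C
Reagents that add atoms: 3,5-bis(benzyloxy)-2-(trimethylsilyl)phenyl trifluoromethanesulfonate C[Si](C)(C)c1c(OCc2ccccc2)cc(OCc2ccccc2)cc1OS(=O)(=O)C(F)(F)F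
Why: Proposed new method: fluoride unmasks aryne 28 from 27 and activates the carbinol of 17 by hydrogen bonding, the oxygen adds to the aryne carbon remote from the flanking benzyloxy group (the distorted, more electrophilic terminus), and the aryl anion 29, placed between the new ether and that benzyloxy group and stabilised inductively by it, attacks the exocyclic imide carbonyl in a 6-exo-trig addition–elimination that closes ring C and expels the oxazolidinone, so O1–C8a and C4–C4a form in one operation. The closest known reactions are the aryne annulation of salicylate esters to xanthones and the O–H insertion of arynes into aliphatic alcohols, and the untested element is an aliphatic beta-hydroxy imide as the two-point partner. No stereocentre is created, since C2 reacts only at oxygen and C3 is untouched, so the (2R,3S) trans pair is that of the aldol adduct, and trans is also the thermodynamic arrangement should C3 enolise. The step needs regioselectivity on the aryne, secured by the 3-alkoxy substituent, and acyl capture faster than protonation of the aryl anion, favoured by the activated imide carbonyl held in a six-membered array and by the aprotic medium. It also needs aryne capture to outrun retro-aldol cleavage, for which the alcohol is never fully deprotonated because no base stronger than CsF is present.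

Step 11
Reactants: 30 protected flavanone–flavone
Product: 31 (2R,3S)-5,7-bis(benzyloxy)-2-[4-(benzyloxy)phenyl]-3-[5-O-benzyl-3',4'-O-(diphenylmethylene)luteolin-8-yl]chroman-4-one (free 7''-hydroxyl)
Conditions: CF3CO2H (10% v/v), anisole (5 equiv), CH2Cl2, 0 °C
Reagents that add atoms: none
Why: Acidolysis of the 4-methoxybenzyl aryl ether with anisole as cation trap, the benzyl ethers and the diphenylmethylene ketal being much less acid-labile at 0 °C and the flavanone centres not being at risk because C3 already has the thermodynamic trans configuration.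

Step 12
Reactants: 31 7''-phenol; 32 sulfur trioxide–pyridine complex; 33 sodium hydrogen carbonate
Product: 34 sodium 7''-O-sulfate of 31
Conditions: SO3·pyridine (5 equiv), pyridine, 40 °C; then aq. NaHCO3
Reagents that add atoms: sulfur trioxide–pyridine complex O=S(=O)([O-])[n+]1ccccc1; sodium hydrogen carbonate [Na+].OC([O-])=O
Why: O-sulfation of a phenol with the sulfur trioxide–pyridine complex, in which the 7''-hydroxyl is the only free hydroxyl so that no selectivity question arises, and the sodium salt should be stable to chromatography.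

Step 13
Reactants: 34 sodium 7''-O-sulfate
Product: 36 target hydrogen sulfate (CNP0314990.1), via sodium salt of the target 35 (not isolated)
Conditions: H2 (1 atm), Pd/C (palladium on carbon), THF/MeOH, 25 °C; then HCl (1.0 equiv), H2O, 0 °C, C18 desalting
Reagents that add atoms: none
Why: Hydrogenolysis should cleave the four benzyl ethers and the diphenylmethylene ketal while the aryl sulfate monoester, the flavone double bond and the flavanone ring survive at 1 atm and room temperature, and one equivalent of acid then gives the hydrogen sulfate.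

Compound list

1 | luteolin | O=c1cc(-c2ccc(O)c(O)c2)oc2cc(O)cc(O)c12 | starting material
2 | dichlorodiphenylmethane | ClC(Cl)(c1ccccc1)c1ccccc1 | starting material
3 | 3',4'-O-(diphenylmethylene)luteolin, 2-(2,2-diphenyl-1,3-benzodioxol-5-yl)-5,7-dihydroxy-4H-chromen-4-one | O=c1cc(-c2ccc3c(c2)OC(c2ccccc2)(c2ccccc2)O3)oc2cc(O)cc(O)c12 | intermediate
4 | 4-methoxybenzyl chloride | COc1ccc(CCl)cc1 | starting material
5 | benzyl bromide | BrCc1ccccc1 | starting material
6 | 7-O-(4-methoxybenzyl)-3',4'-O-(diphenylmethylene)luteolin (not isolated) | O=c1cc(-c2ccc3c(c2)OC(c2ccccc2)(c2ccccc2)O3)oc2cc(OCc3ccc(OC)cc3)cc(O)c12 | intermediate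
7 | 5-O-benzyl-7-O-(4-methoxybenzyl)-3',4'-O-(diphenylmethylene)luteolin | O=c1cc(-c2ccc3c(c2)OC(c2ccccc2)(c2ccccc2)O3)oc2cc(OCc3ccc(OC)cc3)cc(OCc3ccccc3)c12 | intermediate
8 | N-iodosuccinimide | O=C1CCC(=O)N1I | starting material
9 | 8-iodo-5-O-benzyl-7-O-(4-methoxybenzyl)-3',4'-O-(diphenylmethylene)luteolin | O=c1cc(-c2ccc3c(c2)OC(c2ccccc2)(c2ccccc2)O3)oc2c(I)c(OCc3ccc(OC)cc3)cc(OCc3ccccc3)c12 | intermediate
10 | (R)-3-acetyl-4-benzyloxazolidin-2-one | CC(=O)N1[C@H](Cc2ccccc2)COC1=O | starting material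
11 | chlorotrimethylsilane | C[Si](C)(C)Cl | starting material
12 | lithium enolate of 10 (not isolated) | C=C(O[Li])N1[C@H](Cc2ccccc2)COC1=O | intermediate
13 | (R)-4-benzyl-3-[1-(trimethylsilyloxy)ethenyl]oxazolidin-2-one | C=C(O[Si](C)(C)C)N1[C@H](Cc2ccccc2)COC1=O | intermediate
14 | (R)-4-benzyl-3-{2-[5-(benzyloxy)-2-(2,2-diphenyl-1,3-benzodioxol-5-yl)-7-(4-methoxybenzyloxy)-4-oxo-4H-chromen-8-yl]acetyl}oxazolidin-2-one | O=C(Cc1c(OCc2ccc(OC)cc2)cc(OCc2ccccc2)c2c(=O)cc(-c3ccc4c(c3)OC(c3ccccc3)(c3ccccc3)O4)oc12)N1[C@H](Cc2ccccc2)COC1=O | intermediate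
15 | 4-(benzyloxy)benzaldehyde | O=Cc1ccc(OCc2ccccc2)cc1 | starting material
16 | O-trimethylsilyl ether of 17 (not isolated) | O=C([C@H]([C@@H](O[Si](C)(C)C)c1ccc(OCc2ccccc2)cc1)c1c(OCc2ccc(OC)cc2)cc(OCc2ccccc2)c2c(=O)cc(-c3ccc4c(c3)OC(c3ccccc3)(c3ccccc3)O4)oc12)N1[C@H](Cc2ccccc2)COC1=O | intermediate
17 | (R)-4-benzyl-3-{(2S,3R)-3-[4-(benzyloxy)phenyl]-3-hydroxy-2-[5-(benzyloxy)-2-(2,2-diphenyl-1,3-benzodioxol-5-yl)-7-(4-methoxybenzyloxy)-4-oxo-4H-chromen-8-yl]propanoyl}oxazolidin-2-one (anti aldol adduct) | O=C([C@H]([C@@H](O)c1ccc(OCc2ccccc2)cc1)c1c(OCc2ccc(OC)cc2)cc(OCc2ccccc2)c2c(=O)cc(-c3ccc4c(c3)OC(c3ccccc3)(c3ccccc3)O4)oc12)N1[C@H](Cc2ccccc2)COC1=O | intermediate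
18 | 3,5-bis(benzyloxy)phenol | Oc1cc(OCc2ccccc2)cc(OCc2ccccc2)c1 | starting material
19 | isopropyl isocyanate | CC(C)N=C=O | starting material
20 | 3,5-bis(benzyloxy)phenyl N-isopropylcarbamate | CC(C)NC(=O)Oc1cc(OCc2ccccc2)cc(OCc2ccccc2)c1 | intermediate
21 | 3,5-bis(benzyloxy)phenyl N-(tert-butyldimethylsilyl)-N-isopropylcarbamate (not isolated) | CC(C)N(C(=O)Oc1cc(OCc2ccccc2)cc(OCc2ccccc2)c1)[Si](C)(C)C(C)(C)C | intermediate
22 | 2-lithio derivative of 21 (not isolated) | CC(C)N(C(=O)Oc1cc(OCc2ccccc2)cc(OCc2ccccc2)c1[Li])[Si](C)(C)C(C)(C)C | intermediate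
23 | 3,5-bis(benzyloxy)-2-(trimethylsilyl)phenyl N-(tert-butyldimethylsilyl)-N-isopropylcarbamate (not isolated) | CC(C)N(C(=O)Oc1cc(OCc2ccccc2)cc(OCc2ccccc2)c1[Si](C)(C)C)[Si](C)(C)C(C)(C)C | intermediate
24 | 3,5-bis(benzyloxy)-2-(trimethylsilyl)phenyl N-isopropylcarbamate | CC(C)NC(=O)Oc1cc(OCc2ccccc2)cc(OCc2ccccc2)c1[Si](C)(C)C | intermediate
25 | N-phenylbis(trifluoromethanesulfonimide) | O=S(=O)(N(c1ccccc1)S(=O)(=O)C(F)(F)F)C(F)(F)F | starting material
26 | 3,5-bis(benzyloxy)-2-(trimethylsilyl)phenol (not isolated) | Oc1cc(OCc2ccccc2)cc(OCc2ccccc2)c1[Si](C)(C)C | intermediate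
27 | 3,5-bis(benzyloxy)-2-(trimethylsilyl)phenyl trifluoromethanesulfonate | C[Si](C)(C)c1c(OCc2ccccc2)cc(OCc2ccccc2)cc1OS(=O)(=O)C(F)(F)F | intermediate
28 | 3,5-bis(benzyloxy)benzyne (not isolated) | C1#CC(OCc2ccccc2)=CC(OCc2ccccc2)=C1 | intermediate
29 | cesium aryl adduct, the O-[2-cesio-3,5-bis(benzyloxy)phenyl] ether of 17 (not isolated) | O=C([C@H]([C@@H](Oc1cc(OCc2ccccc2)cc(OCc2ccccc2)c1[Cs])c1ccc(OCc2ccccc2)cc1)c1c(OCc2ccc(OC)cc2)cc(OCc2ccccc2)c2c(=O)cc(-c3ccc4c(c3)OC(c3ccccc3)(c3ccccc3)O4)oc12)N1[C@H](Cc2ccccc2)COC1=O | intermediate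
30 | (2R,3S)-5,7-bis(benzyloxy)-2-[4-(benzyloxy)phenyl]-3-[5-(benzyloxy)-2-(2,2-diphenyl-1,3-benzodioxol-5-yl)-7-(4-methoxybenzyloxy)-4-oxo-4H-chromen-8-yl]chroman-4-one | O=C1c2c(OCc3ccccc3)cc(OCc3ccccc3)cc2O[C@@H](c2ccc(OCc3ccccc3)cc2)[C@@H]1c1c(OCc2ccc(OC)cc2)cc(OCc2ccccc2)c2c(=O)cc(-c3ccc4c(c3)OC(c3ccccc3)(c3ccccc3)O4)oc12 | intermediate
31 | (2R,3S)-5,7-bis(benzyloxy)-2-[4-(benzyloxy)phenyl]-3-[5-(benzyloxy)-2-(2,2-diphenyl-1,3-benzodioxol-5-yl)-7-hydroxy-4-oxo-4H-chromen-8-yl]chroman-4-one | O=C1c2c(OCc3ccccc3)cc(OCc3ccccc3)cc2O[C@@H](c2ccc(OCc3ccccc3)cc2)[C@@H]1c1c(O)cc(OCc2ccccc2)c2c(=O)cc(-c3ccc4c(c3)OC(c3ccccc3)(c3ccccc3)O4)oc12 | intermediate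
32 | sulfur trioxide–pyridine complex | O=S(=O)([O-])[n+]1ccccc1 | starting material
33 | sodium hydrogen carbonate | [Na+].OC([O-])=O | starting material
34 | sodium 7''-O-sulfate of 31 | O=C1c2c(OCc3ccccc3)cc(OCc3ccccc3)cc2O[C@@H](c2ccc(OCc3ccccc3)cc2)[C@@H]1c1c(OS(=O)(=O)[O-])cc(OCc2ccccc2)c2c(=O)cc(-c3ccc4c(c3)OC(c3ccccc3)(c3ccccc3)O4)oc12.[Na+] | intermediate
35 | sodium salt of the target (not isolated) | O=C1c2c(O)cc(O)cc2O[C@@H](c2ccc(O)cc2)[C@@H]1c1c(OS(=O)(=O)[O-])cc(O)c2c(=O)cc(-c3ccc(O)c(O)c3)oc12.[Na+] | intermediate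
36 | CNP0314990.1, (2R,3S)-naringenin-(3→8'')-luteolin 7''-O-(hydrogen sulfate) | O=C1c2c(O)cc(O)cc2O[C@@H](c2ccc(O)cc2)[C@@H]1c1c(OS(=O)(=O)O)cc(O)c2c(=O)cc(-c3ccc(O)c(O)c3)oc12 | target

Total step count: 13. Longest linear sequence: 9 steps (steps 1, 2, 3, 5, 6, 10, 11, 12, 13, from luteolin); steps 4 and 7–9 are side branches.

Steps most likely to fail

1. Step 10 (the labelled step). What may go wrong: the aryl anion is protonated before it reaches the imide carbonyl, so that only O-arylation occurs; the aldol adduct undergoes fluoride-induced retro-aldol cleavage; or the carbinol oxygen is transferred onto the ring carbonyl of the oxazolidinone. Fallback, from 17 back to 30, makes the two bonds in separate operations. The alcohol of 17 is arylated with the same aryne under the conditions known for O–H insertion into aliphatic alcohols (27, KF, 18-crown-6, THF, −20 °C, the alcohol serving as proton source), which should give the aryl ether imide F1. LiOH/H2O2 (THF/H2O, 0 °C) then removes the auxiliary to give the 3-aryloxypropanoic acid F2. Intramolecular Friedel–Crafts acylation (trifluoroacetic anhydride, CH2Cl2, 0 °C) on the 3,5-bis(benzyloxy)phenoxy ring, whose two ortho positions are equivalent, closes ring C to 30.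

2. Step 5. What may go wrong: slow oxidative addition and transmetalation at the di-ortho-substituted C8, so that reduction of the C–I bond, desilylation of 13 or ketene loss from the acetyl imide enolate takes over. Fallback, from 9 back to 14, brings in the two-carbon unit as an allyl group. Stille coupling of 9 with allyltributylstannane (Pd(PPh3)4, DMF, 90 °C) should give the 8-allyl flavone F3. Lemieux–Johnson cleavage (OsO4 catalytic, NaIO4, 2,6-lutidine, dioxane/H2O) gives the arylacetaldehyde F4, and Pinnick oxidation (NaClO2, NaH2PO4, 2-methyl-2-butene) gives the arylacetic acid F5. Pivaloyl chloride and Et3N convert F5 into the mixed anhydride F6, which acylates (R)-4-benzyloxazolidin-2-one (LiCl, Et3N, THF) to 14.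

3. Step 6. What may go wrong: poor facial or anti/syn selectivity with the bulky alpha-aryl enolate, or low conversion because enolisation is slow and the aldolate reverts before it is silylated. Fallback, from 14 back to 17, separates C–C bond formation from the setting of the carbinol centre. The lithium enolate of 14 (LiN(SiMe3)2, THF, −78 °C) is C-acylated with 4-(benzyloxy)benzoyl chloride on the face opposite the auxiliary benzyl group to give the beta-keto imide F7, whose alpha centre is held by allylic strain in the imide. Reagent-controlled asymmetric transfer hydrogenation of the aryl ketone (RuCl(p-cymene)[(R,R)-TsDPEN], HCO2H/Et3N, 25 °C) is expected to give the (R)-carbinol, that is 17.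

Further compounds

F1 | step 10 | (R)-4-benzyl-3-{(2S,3R)-3-[4-(benzyloxy)phenyl]-3-[3,5-bis(benzyloxy)phenoxy]-2-[5-(benzyloxy)-2-(2,2-diphenyl-1,3-benzodioxol-5-yl)-7-(4-methoxybenzyloxy)-4-oxo-4H-chromen-8-yl]propanoyl}oxazolidin-2-one | O=C([C@H]([C@@H](Oc1cc(OCc2ccccc2)cc(OCc2ccccc2)c1)c1ccc(OCc2ccccc2)cc1)c1c(OCc2ccc(OC)cc2)cc(OCc2ccccc2)c2c(=O)cc(-c3ccc4c(c3)OC(c3ccccc3)(c3ccccc3)O4)oc12)N1[C@H](Cc2ccccc2)COC1=O
F2 | step 10 | (2S,3R)-3-[4-(benzyloxy)phenyl]-3-[3,5-bis(benzyloxy)phenoxy]-2-[5-(benzyloxy)-2-(2,2-diphenyl-1,3-benzodioxol-5-yl)-7-(4-methoxybenzyloxy)-4-oxo-4H-chromen-8-yl]propanoic acid | O=C(O)[C@H]([C@@H](Oc1cc(OCc2ccccc2)cc(OCc2ccccc2)c1)c1ccc(OCc2ccccc2)cc1)c1c(OCc2ccc(OC)cc2)cc(OCc2ccccc2)c2c(=O)cc(-c3ccc4c(c3)OC(c3ccccc3)(c3ccccc3)O4)oc12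
F3 | step 5 | 8-allyl-5-O-benzyl-7-O-(4-methoxybenzyl)-3',4'-O-(diphenylmethylene)luteolin | C=CCc1c(OCc2ccc(OC)cc2)cc(OCc2ccccc2)c2c(=O)cc(-c3ccc4c(c3)OC(c3ccccc3)(c3ccccc3)O4)oc12
F4 | step 5 | 2-[5-O-benzyl-7-O-(4-methoxybenzyl)-3',4'-O-(diphenylmethylene)luteolin-8-yl]acetaldehyde | O=CCc1c(OCc2ccc(OC)cc2)cc(OCc2ccccc2)c2c(=O)cc(-c3ccc4c(c3)OC(c3ccccc3)(c3ccccc3)O4)oc12
F5 | step 5 | 2-[5-O-benzyl-7-O-(4-methoxybenzyl)-3',4'-O-(diphenylmethylene)luteolin-8-yl]acetic acid | O=C(O)Cc1c(OCc2ccc(OC)cc2)cc(OCc2ccccc2)c2c(=O)cc(-c3ccc4c(c3)OC(c3ccccc3)(c3ccccc3)O4)oc12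
F6 | step 5 | mixed anhydride of F5 with pivalic acid | CC(C)(C)C(=O)OC(=O)Cc1c(OCc2ccc(OC)cc2)cc(OCc2ccccc2)c2c(=O)cc(-c3ccc4c(c3)OC(c3ccccc3)(c3ccccc3)O4)oc12
F7 | step 6 | (R)-4-benzyl-3-{(2S)-3-[4-(benzyloxy)phenyl]-3-oxo-2-[5-(benzyloxy)-2-(2,2-diphenyl-1,3-benzodioxol-5-yl)-7-(4-methoxybenzyloxy)-4-oxo-4H-chromen-8-yl]propanoyl}oxazolidin-2-one | O=C(c1ccc(OCc2ccccc2)cc1)[C@H](c1c(OCc2ccc(OC)cc2)cc(OCc2ccccc2)c2c(=O)cc(-c3ccc4c(c3)OC(c3ccccc3)(c3ccccc3)O4)oc12)C(=O)N1[C@H](Cc2ccccc2)COC1=O
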